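(All constants were drawn at random within sensible limits; the run is a simulation.)

Leftover substrate is where I start in this flask: catalyst intermediate B has two exits and one of them ends the catalyst, so a charge of free catalyst has a budget of substrate.

substrate 1.2 M; partner 1.14 M; free catalyst 12 mM

    substrate + free catalyst → catalyst intermediate A (k1 = 3.15 M⁻¹ s⁻¹)
    partner + catalyst intermediate A ⇌ catalyst intermediate B (K2 = 12.3 M⁻¹, k2 = 6.71 M⁻¹ s⁻¹)
    catalyst intermediate B → catalyst intermediate C (k3 = 7.00 s⁻¹)
    catalyst intermediate C ⇌ released group + catalyst intermediate D (K4 = 0.932 M, k4 = 316 s⁻¹)
    catalyst intermediate D ⇌ free catalyst + product (K5 = 0.61 M, k5 = 3.40 s⁻¹)
    catalyst intermediate B → spent catalyst (k6 = 0.270 s⁻¹)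

- apparent order in partner when 5.0% of the substrate are converted (percent change of the rate of making product for one percent more partner charged)
- apparent order in free catalyst when 5.0% of the substrate are converted (percent change of the rate of making product for one percent more free catalyst charged)

The capture of substrate by free catalyst is irreversible, so each round takes up one substrate, and catalyst intermediate B then goes forward at 7.00 s⁻¹ or dies at 0.270 s⁻¹. One plus the ratio of these exits gives N = 26.9, the turnover number, counted here in substrate: the substrate one catalyst takes up on average before it is spent. At 5.0% conversion the flask has used 0.0600 M of substrate, which by this count leaves an active share of the catalyst of 0.814. By the same count, at fixed conversion the amount spent stays the same when more catalyst is charged, so my estimate of the order in free catalyst is the reciprocal of that share, 1.23.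

For the partner I add the forward waits of the round, each the reciprocal of a pseudo-first-order rate. The partner's wait is 0.138 s of a round of 0.857 s, so my order in partner is that share, 0.161.

The forecast gives 0.17 and 1.24, a shade above my figures, and argues that “at fixed conversion, more catalyst means a smaller spent fraction”. The simulation gives 0.17 and 1.2 at 4.47 s, so the forecast holds on both.

The rate at this conversion is held down in part by the conversion of catalyst intermediate B into spent catalyst: the run without that branch has 1.22 times the actual rate. That branch is also the largest single effect on the order in free catalyst, which goes from 1.2 to 1.0 in that run. N times the catalyst charge is 0.323 M of substrate, and at 400 s, with spent catalyst at >99.9%, this flask has used 0.323 M and has 73.1% of its substrate left over.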